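The target in this flask is paid for in catalyst, so this note for the bench counts what each enzyme earns before it dies.

    starting material + enzyme ⇌ starting complex (K1 = 9.3 /M, k1 = 6700 /M/s)
    second substrate + starting complex ⇌ ternary complex (K2 = 32 /M, k2 = 17000 /M/s)
    ternary complex → enzyme + target (k3 = 6.7 /s)
    gas ⇌ second substrate, rate k4*(csat - [second substrate]) (k4 = 0.085 /s, csat = 34 mM)
    starting complex → spent catalyst (k5 = 0.0017 /s)
    target ⇌ isomer of the product (K6 = 1.2, k6 = 3.3 × 10⁻⁴ /s)

starting material 0.062 M; gas 34 mM (held); enzyme 0.01 mol%; time 15 min

- the target standing at 15 min, as a percentage of the starting material charged
- the change that raises the amount of target at 15 min, in percent of the starting material charged most ("none" if none brings more than 2 percentage points) (violet / ochre / green / none)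
- amount of target at 15 min, in percent of the starting material charged, after violet

- violet: doubling the transfer coefficient of step 4, all else as stated
- ochre: doubling the amount of enzyme, all else as stated
- green: doubling the saturation concentration of gas, all else as stated

In the flask, the gas starts filling the solution with second substrate, and step 4 has a half-time of 0.136 min, far shorter than the run. Its supply at empty, 0.00289 M/s, is far above the most the enzyme can draw, 4.15 × 10⁻⁵ M/s, so we expect the solution to stay near saturation and violet to gain nothing worth the trouble. Ternary complex falls apart backward at 531 /s, much faster than it turns over, so we treat the forms of the enzyme as a pre-equilibrium.

Take as the zero of the scale the even case, with as much ternary complex as starting complex: each enzyme then makes 3940 turnovers before step 5 kills it. Saturation shifts that even case by a factor of 1.09, giving a total turnover number of 4290. Multiplied by the loading, this is 42.9% of the starting material charged, and we call it the ration: at saturation, what has been made at any moment is the ration times the share of catalyst spent.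

Starting complex holds 26.2% of the catalyst still alive, so by 15 min we expect 33.0% of the catalyst charged to be spent and 14.1% of the starting material charged to be made. Taking the target as made evenly, it has stood for half the run on average, and step 6 trims it to 12.0%, our figure for y and for yb. Ochre doubles the ration at the same spent share, giving 24.1%. Green doubles it too, but the spent share falls to 26.8%, giving 19.6%, less than ochre, so we would add enzyme.

The forecast gives 11.8% (from 11% to 12.6%), ochre as the best change and 11.9% after violet, on the ground that “the enzyme stays in fast pre-equilibrium”.

The flask stands at 11.6% of target, and 11.7% after violet, while ochre gains 11 percentage points and green 7.1 points. At 15.0 min the flask has 32.2% of its catalyst spent, and the ration times that share is 13.8%, beside 13.3% of target and isomer of the product standing. A neighbouring flask with 0.25 M of starting material, at the same loading and the same saturation, has the same ration and 45.5% of its catalyst spent, which gives 19.5%; that neighbouring flask holds 18.5% of target and isomer of the product at 15.0 min.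

The constants are those of an exercise; no experiment stands behind them.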